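## Retrosynthetic overview

1. Target 21 comes from hydroxy ketone 18 by equatorial methyl addition at the left-hand C7 ketone, triple O-acetylation and desilylation. The central CH2–CH2 bond comes from a Giese addition of the right-hand primary iodide 17 to the left-hand α-methylene ketone 13.
2. Both 13 and 17 come from one bicyclic building block 10, an oxepane-fused methylenecyclohexane with a pivaloyloxymethyl arm. Ozonolysis/elimination gives 13. α-Face epoxidation, LiAlH4 and iodination give 17, so the two opposite C7 carbinol configurations derive from the same olefin.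
3. 10 comes from the acyclic diepoxy allylsilane 8 by a new silyl-transfer-catalysed cascade. In each bicycle the oxepane C–O bond forms first (epoxide oxygen onto the activated terminal epoxide), then the cyclohexane C–C bond (allylsilane onto the epoxonium ion).
4. 8 comes from geranyl bromide 1 and methyl acetoacetate 2 by dianion alkylation, Z-enol phosphate formation, Kumada coupling with Me3SiCH2MgCl, double Shi epoxidation (fixes C3, C5a, C9a), reduction and pivaloylation.

Locants for the bicyclic units follow perhydro-1-benzoxepine: O1, C2 (gem-dimethyl), C3 (carbinol), C4, C5, C5a (methyl), C6 (carbon bearing the bridge), C7, C8, C9, C9a (CH–O). β is the face of the 5a-methyl, α the opposite face.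

Assumption: metal enolates, alkoxides and other conjugate bases formed by simple deprotonation are treated as their numbered parent compound, and ent-Shi ketone (the L-fructose-derived enantiomer of the usual catalyst) is taken as commercially available.

## Route

Step 1
Reactants: 1 geranyl bromide [(2E)-1-bromo-3,7-dimethylocta-2,6-diene]; 2 methyl acetoacetate
Product: 3 methyl (6E)-7,11-dimethyl-3-oxododeca-6,10-dienoate
Conditions: 2, NaH then n-BuLi, THF, 0 °C; then 1, 0 → 23 °C; aq. HCl quench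
Reagents that add atoms: none
Why: Dianion γ-alkylation of a β-keto ester: the terminal, more basic carbanion displaces the allylic bromide in an SN2 reaction that keeps the E olefin.

Step 2
Reactants: 3 methyl (6E)-7,11-dimethyl-3-oxododeca-6,10-dienoate
Product: 4 methyl (2Z,6E)-3-[(diethoxyphosphoryl)oxy]-7,11-dimethyldodeca-2,6,10-trienoate
Conditions: NaH, Et2O, 0 °C; ClP(O)(OEt)2
Reagents that add atoms: diethyl chlorophosphate, CCOP(=O)(Cl)OCC
Why: O-phosphorylation of the chelated sodium enolate gives the Z enol phosphate, which fixes the later olefin geometry.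

Step 3
Reactants: 4 methyl (2Z,6E)-3-[(diethoxyphosphoryl)oxy]-7,11-dimethyldodeca-2,6,10-trienoate
Product: 5 methyl (2Z,6E)-7,11-dimethyl-3-[(trimethylsilyl)methyl]dodeca-2,6,10-trienoate
Conditions: Me3SiCH2MgCl, Ni(acac)2 (5 mol %), THF, 0 → 23 °C
Reagents that add atoms: (trimethylsilyl)methylmagnesium chloride, C[Si](C)(C)C[Mg]Cl
Why: Nickel-catalysed Kumada coupling of the enol phosphate C–O bond proceeds with retention of olefin geometry, so the silylmethyl group ends cis to the ester (2Z).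

Step 4
Reactants: 5 methyl (2Z,6E)-7,11-dimethyl-3-[(trimethylsilyl)methyl]dodeca-2,6,10-trienoate
Product: 6 methyl (2Z)-5-[(2S,3S)-3-{2-[(2S)-3,3-dimethyloxiran-2-yl]ethyl}-3-methyloxiran-2-yl]-3-[(trimethylsilyl)methyl]pent-2-enoate
Conditions: ent-Shi ketone (0.4 equiv), KHSO5 (as 2KHSO5·KHSO4·K2SO4), K2CO3, Bu4NHSO4, MeCN/CH2(OMe)2/aq. Na2B4O7 buffer (pH 10.5), 0 °C
Reagents that add atoms: potassium peroxymonosulfate, [K+].[O-]S(=O)(=O)OO
Why: Shi asymmetric epoxidation: the dioxirane from the L-fructose-derived ketone delivers oxygen to the two trisubstituted alkyl olefins through the spiro transition state, setting the (2S,3S) and (2S) epoxide centres by catalyst control, while the ester-conjugated olefin is too electron-poor to react.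

Step 5
Reactants: 6 diepoxy silylmethyl enoate (as in step 4)
Product: 7 (2Z)-5-[(2S,3S)-3-{2-[(2S)-3,3-dimethyloxiran-2-yl]ethyl}-3-methyloxiran-2-yl]-3-[(trimethylsilyl)methyl]pent-2-en-1-ol
Conditions: i-Bu2AlH (2.2 equiv), CH2Cl2, −78 °C; aq. KNaC4H4O6 work-up
Reagents that add atoms: none
Why: Hydride (DIBAL) 1,2-reduction of the conjugated ester at −78 °C gives the allylic alcohol and leaves the trisubstituted epoxides and the C–Si bond untouched.

Step 6
Reactants: 7 diepoxy allylic alcohol (as in step 5)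
Product: 8 (2Z)-5-[(2S,3S)-3-{2-[(2S)-3,3-dimethyloxiran-2-yl]ethyl}-3-methyloxiran-2-yl]-3-[(trimethylsilyl)methyl]pent-2-en-1-yl 2,2-dimethylpropanoate
Conditions: t-BuCOCl, pyridine, DMAP (cat.), CH2Cl2, 0 °C
Reagents that add atoms: pivaloyl chloride, CC(C)(C)C(=O)Cl
Why: Nucleophile-catalysed acylation of the primary allylic alcohol gives a robust ester that later serves as leaving group (left-hand half) or masked hydroxymethyl group (right-hand half).

Step 7
Reactants: 8 diepoxy allylsilane pivalate (as in step 6)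
Product: 10 [(3S,5aS,6R,9aS)-3-hydroxy-2,2,5a-trimethyl-7-methylideneperhydro-1-benzoxepin-6-yl]methyl 2,2-dimethylpropanoate, via trimethylsilyl ether 9 (not isolated)
Conditions: Me3SiNTf2 (10 mol %), 2,6-di-tert-butyl-4-methylpyridine (10 mol %), CH2Cl2, −78 °C; then K2CO3, MeOH, 23 °C
Reagents that add atoms: none
Why: Proposed new method: a silyl-transfer-catalysed cycloisomerisation in which catalytic Me3SiNTf2 silylates the terminal epoxide, the internal epoxide oxygen opens it at the tertiary carbon to give a bicyclic epoxonium ion, the γ-carbon of the Z allylsilane attacks the tertiary epoxonium carbon with inversion through a chair transition state (this sets C5a and places the C6 arm equatorial, while C3 and C9a are carried over from the epoxides), and the β-silyl cation then returns Me3Si+ to the triflimide, which leaves the exocyclic methylene and regenerates the catalyst so that the silicon migrates from carbon to the C3 oxygen with no stoichiometric promoter; the closest known reaction types are the stoichiometric silyl triflate-promoted tandem oxa-/carbacyclisation of diepoxides terminated by enol silanes and the silylium-catalysed Hosomi–Sakurai allylation.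

Step 8
Reactants: 10 bicyclic hydroxy pivalate (as in step 7)
Product: 13 (3S,5aS,9aS)-3-hydroxy-2,2,5a-trimethyl-6-methylideneperhydro-1-benzoxepin-7-one, via ozonide 11 (not isolated), via pivaloyloxy ketone 12 (not isolated)
Conditions: O3, CH2Cl2, −78 °C; PPh3, −78 → 23 °C; then DBU, 0 °C
Reagents that add atoms: ozone, O=[O+][O-]
Why: Ozonolysis of the 1,1-disubstituted olefin gives the C7 ketone and E1cB loss of pivalate then gives the α-methylene ketone, which cannot isomerise into the ring because C5a is quaternary.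

Step 9
Reactants: 10 bicyclic hydroxy pivalate (as in step 7)
Product: 14 [(3S,5aS,6R,9aS)-3-(tert-butyldimethylsilyloxy)-2,2,5a-trimethyl-7-methylideneperhydro-1-benzoxepin-6-yl]methyl 2,2-dimethylpropanoate
Conditions: t-BuMe2SiOTf, 2,6-lutidine, CH2Cl2, −78 → 0 °C
Reagents that add atoms: tert-butyldimethylsilyl triflate, CC(C)(C)[Si](C)(C)OS(=O)(=O)C(F)(F)F
Why: Silyl triflate silylation of the hindered secondary C3 alcohol installs the ether that keeps this oxygen free of acetate until the last step.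

Step 10
Reactants: 14 silyl ether (as in step 9)
Product: 15 [(3S,5aS,6R,7S,9aS)-3-(tert-butyldimethylsilyloxy)-2,2,5a-trimethylperhydrospiro[1-benzoxepine-7,2'-oxiran]-6-yl]methyl 2,2-dimethylpropanoate (oxirane oxygen α, equatorial)
Conditions: mCPBA, NaHCO3, CH2Cl2, 0 °C
Reagents that add atoms: 3-chloroperbenzoic acid, OOC(=O)c1cccc(Cl)c1
Why: Prilezhaev epoxidation: the peracid approaches the exocyclic olefin from the α face because the β (axial) trajectory is blocked by the syn-axial 5a-methyl, which sets C7 with the oxirane oxygen equatorial.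

Step 11
Reactants: 15 spiro-epoxide (as in step 10)
Product: 16 (3S,5aS,6R,7S,9aS)-3-(tert-butyldimethylsilyloxy)-6-(hydroxymethyl)-2,2,5a,7-tetramethylperhydro-1-benzoxepin-7-ol
Conditions: LiAlH4, THF, 0 → 40 °C
Reagents that add atoms: none
Why: Hydride opening of the epoxide at its unsubstituted carbon (SN2) turns the oxirane CH2 into the axial C7 methyl and leaves the equatorial tertiary alcohol with C7 unchanged, while the pivalate is reduced to the primary alcohol.

Step 12
Reactants: 16 diol (as in step 11)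
Product: 17 (3S,5aS,6S,7S,9aS)-3-(tert-butyldimethylsilyloxy)-6-(iodomethyl)-2,2,5a,7-tetramethylperhydro-1-benzoxepin-7-ol
Conditions: PPh3, I2, imidazole, CH2Cl2, 0 → 23 °C
Reagents that add atoms: iodine, [I][I]
Why: Appel-type iodination converts only the primary alcohol, since the tertiary C7 alkoxyphosphonium cannot undergo SN2 displacement (the C6 descriptor changes only through CIP priorities).

Step 13
Reactants: 13 α-methylene ketone (as in step 8, 1.5 equiv); 17 primary iodide (as in step 12)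
Product: 18 (3S,5aS,6S,9aS)-6-{2-[(3S,5aS,6S,7S,9aS)-3-(tert-butyldimethylsilyloxy)-7-hydroxy-2,2,5a,7-tetramethylperhydro-1-benzoxepin-6-yl]ethyl}-3-hydroxy-2,2,5a-trimethylperhydro-1-benzoxepin-7-one
Conditions: (Me3Si)3SiH (slow addition), AIBN (20 mol %), PhMe, 80 °C
Reagents that add atoms: none
Why: Giese reaction: the nucleophilic primary radical from 17 adds to the unhindered exocyclic β-carbon of enone 13 and the α-keto radical takes a hydrogen atom axially from the α face, so the new chain is equatorial at C6 (also the thermodynamic epimer).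

Step 14
Reactants: 18 hydroxy ketone (as in step 13)
Product: 19 (3S,5aS,6S,7R,9aS)-6-{2-[(3S,5aS,6S,7S,9aS)-3-(tert-butyldimethylsilyloxy)-7-hydroxy-2,2,5a,7-tetramethylperhydro-1-benzoxepin-6-yl]ethyl}-2,2,5a,7-tetramethylperhydro-1-benzoxepine-3,7-diol
Conditions: MeLi (6 equiv), CeCl3 (6 equiv), THF, −78 °C
Reagents that add atoms: methyllithium, [Li]C
Why: Organocerium 1,2-addition suppresses enolisation, and the methyl enters equatorially because the axial trajectory is blocked by the syn-axial 5a-methyl, giving the axial tertiary alcohol (7R).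

Step 15
Reactants: 19 triol (as in step 14)
Product: 20 (3S,5aS,6S,7R,9aS)-6-{2-[(3S,5aS,6S,7S,9aS)-7-acetoxy-3-(tert-butyldimethylsilyloxy)-2,2,5a,7-tetramethylperhydro-1-benzoxepin-6-yl]ethyl}-2,2,5a,7-tetramethylperhydro-1-benzoxepine-3,7-diyl diacetate
Conditions: LiN(SiMe3)2 (3.5 equiv), THF, −78 → 0 °C; then Ac2O (6 equiv), 0 → 23 °C
Reagents that add atoms: acetic anhydride, CC(=O)OC(C)=O
Why: O-acylation of the three lithium alkoxides with acetic anhydride esterifies the secondary and both hindered tertiary hydroxyls without touching any stereocentre, while the silyl ether shields the right-hand C3 oxygen.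

Step 16
Reactants: 20 triacetate silyl ether (as in step 15)
Product: 21 target CNP0169816.1
Conditions: HF·pyridine, pyridine/THF, 0 → 23 °C
Reagents that add atoms: none
Why: Fluoride-driven desilylation (Si–F bond formation) under buffered conditions frees the right-hand C3 hydroxyl without acetate cleavage or migration.

## Compound list

1 | geranyl bromide, (2E)-1-bromo-3,7-dimethylocta-2,6-diene | CC(C)=CCC/C(C)=C/CBr | starting material
2 | methyl acetoacetate (methyl 3-oxobutanoate) | CC(=O)CC(=O)OC | starting material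
3 | methyl (6E)-7,11-dimethyl-3-oxododeca-6,10-dienoate | CC(C)=CCC/C(C)=C/CCC(=O)CC(=O)OC | intermediate
4 | methyl (2Z,6E)-3-[(diethoxyphosphoryl)oxy]-7,11-dimethyldodeca-2,6,10-trienoate | CC(C)=CCC/C(C)=C/CC/C(OP(=O)(OCC)OCC)=C/C(=O)OC | intermediate
5 | methyl (2Z,6E)-7,11-dimethyl-3-[(trimethylsilyl)methyl]dodeca-2,6,10-trienoate | CC(C)=CCC/C(C)=C/CC/C(C[Si](C)(C)C)=C/C(=O)OC | intermediate
6 | methyl (2Z)-5-[(2S,3S)-3-{2-[(2S)-3,3-dimethyloxiran-2-yl]ethyl}-3-methyloxiran-2-yl]-3-[(trimethylsilyl)methyl]pent-2-enoate | CC1(C)O[C@H]1CC[C@]2(C)O[C@H]2CC/C(C[Si](C)(C)C)=C/C(=O)OC | intermediate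
7 | (2Z)-5-[(2S,3S)-3-{2-[(2S)-3,3-dimethyloxiran-2-yl]ethyl}-3-methyloxiran-2-yl]-3-[(trimethylsilyl)methyl]pent-2-en-1-ol | CC1(C)O[C@H]1CC[C@]2(C)O[C@H]2CC/C(C[Si](C)(C)C)=C/CO | intermediate
8 | (2Z)-5-[(2S,3S)-3-{2-[(2S)-3,3-dimethyloxiran-2-yl]ethyl}-3-methyloxiran-2-yl]-3-[(trimethylsilyl)methyl]pent-2-en-1-yl 2,2-dimethylpropanoate | CC1(C)O[C@H]1CC[C@]2(C)O[C@H]2CC/C(C[Si](C)(C)C)=C/COC(=O)C(C)(C)C | intermediate
9 | [(3S,5aS,6R,9aS)-2,2,5a-trimethyl-7-methylidene-3-(trimethylsilyloxy)perhydro-1-benzoxepin-6-yl]methyl 2,2-dimethylpropanoate | CC(C)(C)C(=O)OC[C@H]1[C@]2(C)CC[C@H](O[Si](C)(C)C)C(C)(C)O[C@H]2CCC1=C | intermediate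
10 | [(3S,5aS,6R,9aS)-3-hydroxy-2,2,5a-trimethyl-7-methylideneperhydro-1-benzoxepin-6-yl]methyl 2,2-dimethylpropanoate | CC(C)(C)C(=O)OC[C@H]1[C@]2(C)CC[C@H](O)C(C)(C)O[C@H]2CCC1=C | intermediate
11 | ozonide of 10: [(3S,5aS,6R,9aS)-3-hydroxy-2,2,5a-trimethylperhydrospiro[1-benzoxepine-7,3'-[1,2,4]trioxolan]-6-yl]methyl 2,2-dimethylpropanoate (spiro carbon unassigned) | CC(C)(C)C(=O)OC[C@H]1[C@]2(C)CC[C@H](O)C(C)(C)O[C@H]2CCC13OCOO3 | intermediate
12 | [(3S,5aS,6R,9aS)-3-hydroxy-2,2,5a-trimethyl-7-oxoperhydro-1-benzoxepin-6-yl]methyl 2,2-dimethylpropanoate | CC(C)(C)C(=O)OC[C@H]1[C@]2(C)CC[C@H](O)C(C)(C)O[C@H]2CCC1=O | intermediate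
13 | (3S,5aS,9aS)-3-hydroxy-2,2,5a-trimethyl-6-methylideneperhydro-1-benzoxepin-7-one | C=C1[C@]2(C)CC[C@H](O)C(C)(C)O[C@H]2CCC1=O | intermediate
14 | [(3S,5aS,6R,9aS)-3-(tert-butyldimethylsilyloxy)-2,2,5a-trimethyl-7-methylideneperhydro-1-benzoxepin-6-yl]methyl 2,2-dimethylpropanoate | CC(C)(C)C(=O)OC[C@H]1[C@]2(C)CC[C@H](O[Si](C)(C)C(C)(C)C)C(C)(C)O[C@H]2CCC1=C | intermediate
15 | [(3S,5aS,6R,7S,9aS)-3-(tert-butyldimethylsilyloxy)-2,2,5a-trimethylperhydrospiro[1-benzoxepine-7,2'-oxiran]-6-yl]methyl 2,2-dimethylpropanoate (oxirane oxygen α, equatorial) | CC(C)(C)C(=O)OC[C@H]1[C@]2(C)CC[C@H](O[Si](C)(C)C(C)(C)C)C(C)(C)O[C@H]2CC[C@]1(C3)O3 | intermediate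
16 | (3S,5aS,6R,7S,9aS)-3-(tert-butyldimethylsilyloxy)-6-(hydroxymethyl)-2,2,5a,7-tetramethylperhydro-1-benzoxepin-7-ol | OC[C@H]1[C@]2(C)CC[C@H](O[Si](C)(C)C(C)(C)C)C(C)(C)O[C@H]2CC[C@]1(C)O | intermediate
17 | (3S,5aS,6S,7S,9aS)-3-(tert-butyldimethylsilyloxy)-6-(iodomethyl)-2,2,5a,7-tetramethylperhydro-1-benzoxepin-7-ol | IC[C@H]1[C@]2(C)CC[C@H](O[Si](C)(C)C(C)(C)C)C(C)(C)O[C@H]2CC[C@]1(C)O | intermediate
18 | (3S,5aS,6S,9aS)-6-{2-[(3S,5aS,6S,7S,9aS)-3-(tert-butyldimethylsilyloxy)-7-hydroxy-2,2,5a,7-tetramethylperhydro-1-benzoxepin-6-yl]ethyl}-3-hydroxy-2,2,5a-trimethylperhydro-1-benzoxepin-7-one | C(C[C@H]1[C@]2(C)CC[C@H](O[Si](C)(C)C(C)(C)C)C(C)(C)O[C@H]2CC[C@]1(C)O)[C@H]1[C@]2(C)CC[C@H](O)C(C)(C)O[C@H]2CCC1=O | intermediate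
19 | (3S,5aS,6S,7R,9aS)-6-{2-[(3S,5aS,6S,7S,9aS)-3-(tert-butyldimethylsilyloxy)-7-hydroxy-2,2,5a,7-tetramethylperhydro-1-benzoxepin-6-yl]ethyl}-2,2,5a,7-tetramethylperhydro-1-benzoxepine-3,7-diol | C(C[C@H]1[C@]2(C)CC[C@H](O[Si](C)(C)C(C)(C)C)C(C)(C)O[C@H]2CC[C@]1(C)O)[C@H]1[C@]2(C)CC[C@H](O)C(C)(C)O[C@H]2CC[C@@]1(C)O | intermediate
20 | (3S,5aS,6S,7R,9aS)-6-{2-[(3S,5aS,6S,7S,9aS)-7-acetoxy-3-(tert-butyldimethylsilyloxy)-2,2,5a,7-tetramethylperhydro-1-benzoxepin-6-yl]ethyl}-2,2,5a,7-tetramethylperhydro-1-benzoxepine-3,7-diyl diacetate | C(C[C@H]1[C@]2(C)CC[C@H](O[Si](C)(C)C(C)(C)C)C(C)(C)O[C@H]2CC[C@]1(C)OC(C)=O)[C@H]1[C@]2(C)CC[C@H](OC(C)=O)C(C)(C)O[C@H]2CC[C@@]1(C)OC(C)=O | intermediate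
21 | CNP0169816.1, (3S,5aS,6S,7R,9aS)-6-{2-[(3S,5aS,6S,7S,9aS)-7-acetoxy-3-hydroxy-2,2,5a,7-tetramethylperhydro-1-benzoxepin-6-yl]ethyl}-2,2,5a,7-tetramethylperhydro-1-benzoxepine-3,7-diyl diacetate | CC(=O)O[C@H]1CC[C@]2(C)[C@H](CC[C@@](C)(OC(C)=O)[C@H]2CC[C@H]2[C@]3(C)CC[C@H](O)C(C)(C)O[C@H]3CC[C@]2(C)OC(C)=O)OC1(C)C | target

## Step count and risk

Total step count: 16. Longest linear sequence: 15 steps (steps 1–7, 9–12, 13–16). The left-hand branch (step 8) adds one step off the main line.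

The three steps most likely to fail:

Step 7 (the proposed silyl-transfer cascade). Risks are protodesilylation of the allylsilane, ionisation of the allylic pivalate, or interruption of the epoxonium relay. The fallback uses only known chemistry; it sets out from 3 and comes back at 10. ent-Shi epoxidation of 3 under NaHCO3-buffered KHSO5 (pH 8) gives the diepoxy keto ester F2. NaH and t-BuMe2SiCl give the Z silyl enol ether F3. The established stoichiometric tandem oxa-/carbacyclisation with an enol silane terminator (Me3SiOTf 1.1 equiv, 2,6-di-tert-butyl-4-methylpyridine, CH2Cl2, −78 °C) gives the bicyclic keto ester trimethylsilyl ether F4, and K2CO3/MeOH frees the hydroxy keto ester F5. Zn/CH2Br2/TiCl4 methylenation of the ketone gives the methylidene ester F6, LiAlH4 gives the diol F7, and pivaloylation of the primary hydroxyl only (t-BuCOCl 1.05 equiv, pyridine, −20 °C) returns 10.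

Step 4 (double Shi epoxidation next to the silylmethyl enoate). The γ-silyl enoate may desilylate or be oxidised in the basic peroxide medium. The fallback installs silicon after the epoxides; it sets out from 4 and comes back at 6. The same ent-Shi conditions applied to 4, whose phosphoryloxy enoate olefin is inert, give the diepoxy enol phosphate F1. Ni(acac)2-catalysed Kumada coupling of F1 with Me3SiCH2MgCl at 0 °C then gives 6.

Step 14 (methyl addition to the hindered, enolisable C7 ketone). Risks are enolisation or erosion of facial selectivity. The fallback replaces kinetic organometallic addition by a reversible ylide addition; it sets out from 18 and comes back at 19. Dimethylsulfoxonium methylide (Me3S(O)I, NaH, DMSO, 23 → 50 °C; Corey–Chaykovsky) forms the equatorial C–C bond under thermodynamic control and closes to the spiro-epoxide F8 (oxygen axial, β). LiAlH4 in THF opens F8 at CH2 to give the equatorial methyl and axial alcohol of 19.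

Further compounds
F1 | step 4 | methyl (2Z)-3-[(diethoxyphosphoryl)oxy]-5-[(2S,3S)-3-{2-[(2S)-3,3-dimethyloxiran-2-yl]ethyl}-3-methyloxiran-2-yl]pent-2-enoate | CC1(C)O[C@H]1CC[C@]2(C)O[C@H]2CC/C(OP(=O)(OCC)OCC)=C/C(=O)OC
F2 | step 7 | methyl 5-[(2S,3S)-3-{2-[(2S)-3,3-dimethyloxiran-2-yl]ethyl}-3-methyloxiran-2-yl]-3-oxopentanoate | CC1(C)O[C@H]1CC[C@]2(C)O[C@H]2CCC(=O)CC(=O)OC
F3 | step 7 | methyl (2Z)-3-(tert-butyldimethylsilyloxy)-5-[(2S,3S)-3-{2-[(2S)-3,3-dimethyloxiran-2-yl]ethyl}-3-methyloxiran-2-yl]pent-2-enoate | CC1(C)O[C@H]1CC[C@]2(C)O[C@H]2CC/C(O[Si](C)(C)C(C)(C)C)=C/C(=O)OC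
F4 | step 7 | methyl (3S,5aS,6S,9aS)-2,2,5a-trimethyl-7-oxo-3-(trimethylsilyloxy)perhydro-1-benzoxepine-6-carboxylate | COC(=O)[C@H]1[C@]2(C)CC[C@H](O[Si](C)(C)C)C(C)(C)O[C@H]2CCC1=O
F5 | step 7 | methyl (3S,5aS,6S,9aS)-3-hydroxy-2,2,5a-trimethyl-7-oxoperhydro-1-benzoxepine-6-carboxylate | COC(=O)[C@H]1[C@]2(C)CC[C@H](O)C(C)(C)O[C@H]2CCC1=O
F6 | step 7 | methyl (3S,5aS,6R,9aS)-3-hydroxy-2,2,5a-trimethyl-7-methylideneperhydro-1-benzoxepine-6-carboxylate | COC(=O)[C@H]1[C@]2(C)CC[C@H](O)C(C)(C)O[C@H]2CCC1=C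
F7 | step 7 | (3S,5aS,6R,9aS)-6-(hydroxymethyl)-2,2,5a-trimethyl-7-methylideneperhydro-1-benzoxepin-3-ol | OC[C@H]1[C@]2(C)CC[C@H](O)C(C)(C)O[C@H]2CCC1=C
F8 | step 14 | (3S,5aS,6S,7R,9aS)-6-{2-[(3S,5aS,6S,7S,9aS)-3-(tert-butyldimethylsilyloxy)-7-hydroxy-2,2,5a,7-tetramethylperhydro-1-benzoxepin-6-yl]ethyl}-2,2,5a-trimethylperhydrospiro[1-benzoxepine-7,2'-oxiran]-3-ol (oxirane oxygen β, axial) | C(C[C@H]1[C@]2(C)CC[C@H](O[Si](C)(C)C(C)(C)C)C(C)(C)O[C@H]2CC[C@]1(C)O)[C@H]1[C@]2(C)CC[C@H](O)C(C)(C)O[C@H]2CC[C@@]1(C3)O3
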